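9.00 is what an excess of 80% asks for: D must stand at that many times Q. In this kinetic resolution the single-handed catalyst G turns Q, with reagent L, into E. In the south-east run, charged with twice the flask's Q and D, the mirror image D read 50.3% at first and 49.3% at the end.

the same everywhere: L 1.71 M; G 1.1 mM

| charge | Q | D | remark | time |
|---|---|---|---|---|
| south-east | 1.1 M | 1.1 M | run made earlier |  |
| flask | 0.57 M | 0.57 M |  | 1.0 h |

south-east run (percent of the Q and D together charged)

| time / min | D / % | Q / % | E / % |
|---|---|---|---|
| 0.667 | 50.3 | 45.1 | 6.0 |
| 2.00 | 50.0 | 38.2 | 11.2 |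
| 3.00 | 49.2 | 34.5 | 13.9 |
| 5.00 | 49.4 | 29.8 | 18.3 |
| 8.00 | 48.9 | 24.5 | 20.7 |
| 10.0 | 49.4 | 22.4 | 23.9 |
| 12.0 | 49.3 | 20.6 | 23.6 |

(each reading ± 0.5 percentage points)

* whether the excess of D over Q among what is left of the two reaches 80% by 1.0 h (yes / no)
* the highest excess of D over Q among what is left of the two up to 1.0 h

- G is single-handed; Q and D are mirror images of each other, charged as a racemate, each of them at the stated concentration
- what was read earlier has a scatter of 0.5 percentage points, one standard deviation

Q falls by factors, so I counted in powers of ten. Let N = log(D/Q), the common logarithm, which starts at zero from equal charges. The target then needs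

N = 0.954

and these decades needed are what I carried.

The south-east run had gained

N = 0.379 at 12.0 min

but its pace was slowing. Over the first reading it read 0.0711 min⁻¹, and from 8.00 min to 12.0 min

pace = 0.0188 min⁻¹

The flask has the south-east charges of L and G but half its Q and D; my own rough reckoning took the south-east gain at 12.0 min and held that late pace to the end:

need met at 42.6 min

N at the end = 1.28

excess = 90.1%

So I said the target falls within the hour.

The forecast also said yes, but with a top of 96%, higher than my figure, on the ground that “Integrating gives Q ≈ 0.008 M at 1 h.”

The flask answered yes with a top of 88.8%, and at 1.00 h it kept 95% of its D and 5.6% of its Q, which is 1.23 decades against the 0.954 needed.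

    L + G + Q → G + E (k = 100 M⁻² min⁻¹)
    E ⇌ X (k = 0.0360 min⁻¹)
    G ⇌ J (K = 0.760, k = 0.180 min⁻¹)
    L + G + D → G + X (k = 1.70 M⁻² min⁻¹)
    2 G → Z (k = 36.0 M⁻¹ min⁻¹)

At 0.0982 h the half-life of Q by its step with L and G in the flask was 0.16 h, shorter than the hour. Each half-life of Q adds 0.301 decades while D stands still, so the need is 3.17 half-lives, or 0.494 h if that half-life held, and the flask took 0.653 h.

The numbers in the tables stem from a simulated flask with made-up constants; scatter was added.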